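The route rests on cutting the ester between its carbonyl carbon and the aryl ipso carbon. The ester oxygen sits on C3 of the cyclopentane ring (azulene numbering), a fully substituted carbinol carbon flanked by isopropyl and ring-fusion C3a, which resists ordinary O-aroylation. The key step therefore arms this oxygen as an imidazole-1-carboxylate and lets 4-(silyloxy)phenylmagnesium bromide add once to its carbonyl, forming the aryl–carbonyl bond; the crowded tert-alkyl ester that results shuts down a second addition. The precursor is the complete trans-hydroazulene with O4 silylated and C7 still a methylene, built by tandem asymmetric conjugate addition–aldol, isopropyl addition and ring-closing metathesis; late allylic oxidation installs the enone.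

Key step: step 6

Remark: locants follow the azulene numbering of the target (C3 carries the ester oxygen and isopropyl, C3a/C8a are the ring fusion, C4 carries the hydroxyl, C5=C6 is the alkene, C7 the ketone). The catalyst antipode in step 1 is assumed to be the one that delivers the (3S) enolate.

Step 1
Reactants: 1 3-methylcyclopent-2-en-1-one; 2 4-bromo-2-methylbut-1-ene; 3 prop-2-enal (acrolein)
Product: 6 (2S,3S)-2-[(1S)-1-hydroxyprop-2-en-1-yl]-3-methyl-3-(3-methylbut-3-en-1-yl)cyclopentan-1-one, via homoallyl Grignard reagent 4 (not isolated), via magnesium enolate 5 (not isolated)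
Conditions: 2, Mg, Et2O; then 1, Cu(OTf)2 (3 mol %), chiral imidazolinium salt (NHC precursor, 4 mol %), Et2O, −30 °C; then 3, −78 °C; aq NH4Cl
Reagents that add atoms: none
Why: Copper/chiral NHC-catalysed asymmetric conjugate addition of the Grignard reagent to the β-methyl enone sets the quaternary centre (3S), and the regiodefined magnesium (E)-enolate then adds to acrolein through a closed Zimmerman–Traxler transition state on the face anti to the larger homoallyl arm, which should give the anti aldol with the new C2 substituent cis to the C3 methyl (2S,1'S).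

Step 2
Reactants: 6 (2S,3S)-2-[(1S)-1-hydroxyprop-2-en-1-yl]-3-methyl-3-(3-methylbut-3-en-1-yl)cyclopentan-1-one
Product: 7 (2S,3S)-2-[(1S)-1-[(tert-butyldimethylsilyl)oxy]prop-2-en-1-yl]-3-methyl-3-(3-methylbut-3-en-1-yl)cyclopentan-1-one
Conditions: TBSOTf, 2,6-lutidine, CH2Cl2, −78 °C
Reagents that add atoms: tert-butyldimethylsilyl trifluoromethanesulfonate, CC(C)(C)[Si](C)(C)OS(=O)(=O)C(F)(F)F
Why: Silylation of the secondary allylic alcohol with a silyl triflate and a hindered base at low temperature should outrun retro-aldol cleavage and enol silylation, and it blocks this oxygen for the later alkoxide chemistry without touching a stereocentre.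

Step 3
Reactants: 7 (2S,3S)-2-[(1S)-1-[(tert-butyldimethylsilyl)oxy]prop-2-en-1-yl]-3-methyl-3-(3-methylbut-3-en-1-yl)cyclopentan-1-one
Product: 8 (1R,2S,3S)-2-[(1S)-1-[(tert-butyldimethylsilyl)oxy]prop-2-en-1-yl]-3-methyl-3-(3-methylbut-3-en-1-yl)-1-(propan-2-yl)cyclopentan-1-ol
Conditions: iPrMgCl, anhydrous CeCl3, THF, −78 to 0 °C; aq NH4Cl
Reagents that add atoms: isopropylmagnesium chloride, CC(C)[Mg]Cl
Why: The organocerium reagent formed from the Grignard reagent and CeCl3 adds 1,2 to the hindered, enolisable ketone without deprotonating it, and attack anti to the bulky C2 side chain should place isopropyl trans to that chain and the new hydroxyl cis to it (1R).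

Step 4
Reactants: 8 (1R,2S,3S)-2-[(1S)-1-[(tert-butyldimethylsilyl)oxy]prop-2-en-1-yl]-3-methyl-3-(3-methylbut-3-en-1-yl)-1-(propan-2-yl)cyclopentan-1-ol
Product: 9 (3R,3aS,4S,8aS)-4-[(tert-butyldimethylsilyl)oxy]-6,8a-dimethyl-3-(propan-2-yl)-1,2,3,3a,4,7,8,8a-octahydroazulen-3-ol
Conditions: Grubbs second-generation catalyst (5 mol %), toluene (0.005 M), 80 °C
Reagents that add atoms: none
Why: Ring-closing metathesis of the monosubstituted and the 1,1-disubstituted alkene on the trans-disposed arms of the cyclopentane releases ethene and should close the seven-membered ring as a trisubstituted cycloalkene, giving the trans-fused hydroazulene without touching a stereocentre.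

Step 5
Reactants: 9 (3R,3aS,4S,8aS)-4-[(tert-butyldimethylsilyl)oxy]-6,8a-dimethyl-3-(propan-2-yl)-1,2,3,3a,4,7,8,8a-octahydroazulen-3-ol
Product: 11 (3R,3aS,4S,8aS)-4-[(tert-butyldimethylsilyl)oxy]-6,8a-dimethyl-3-(propan-2-yl)-1,2,3,3a,4,7,8,8a-octahydroazulen-3-yl 1H-imidazole-1-carboxylate, via potassium alkoxide 10 (not isolated)
Conditions: KH, THF, 0 °C; then CDI, 0 °C to rt; aq NH4Cl
Reagents that add atoms: 1,1'-carbonyldiimidazole, O=C(n1ccnc1)n1ccnc1
Why: Deprotonation gives a tertiary potassium alkoxide that is acylated by the small planar carbonyl of CDI (alkoxycarbonyl imidazole formation), while silyl migration from O4 to the far more crowded tertiary oxygen is uphill, so the carbonyl carbon of the future ester is placed regiospecifically on O3.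

Step 6
Reactants: 11 (3R,3aS,4S,8aS)-4-[(tert-butyldimethylsilyl)oxy]-6,8a-dimethyl-3-(propan-2-yl)-1,2,3,3a,4,7,8,8a-octahydroazulen-3-yl 1H-imidazole-1-carboxylate; 12 (4-bromophenoxy)(tert-butyl)dimethylsilane
Product: 14 (3R,3aS,4S,8aS)-4-[(tert-butyldimethylsilyl)oxy]-6,8a-dimethyl-3-(propan-2-yl)-1,2,3,3a,4,7,8,8a-octahydroazulen-3-yl 4-[(tert-butyldimethylsilyl)oxy]benzoate, via aryl Grignard reagent 13 (not isolated)
Conditions: 12, Mg, THF, rt; then 11, THF, 0 °C to rt; aq NH4Cl
Reagents that add atoms: none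
Why: The aryl Grignard reagent adds to the carbonyl of the N-acyl imidazole (magnesium binds the carbonyl oxygen and N3), and the tetrahedral adduct collapses by loss of imidazolide, the best leaving group present, so the aryl–carbonyl bond forms on a carbonyl already fixed to the hindered C3 oxygen. The closest known reaction types are the ester synthesis from Grignard reagents and alkyl imidazole-1-carboxylates and the tert-butoxycarbonylation of aryl-metal reagents with di-tert-butyl dicarbonate. No ring is closed and no stereocentre is formed; C3, C3a, C4 and C8a are untouched. The step needs mono-addition: the product is a tert-alkyl ester flanked by isopropyl and the ring fusion and deactivated by the para silyloxy donor, so it should resist a second addition to ketone or carbinol. It also needs chemoselectivity, which the substrate secures because C7 is still CH2 and O4 is silylated, leaving no other electrophile and no free hydroxyl to which the acyl group could shift.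

Step 7
Reactants: 14 (3R,3aS,4S,8aS)-4-[(tert-butyldimethylsilyl)oxy]-6,8a-dimethyl-3-(propan-2-yl)-1,2,3,3a,4,7,8,8a-octahydroazulen-3-yl 4-[(tert-butyldimethylsilyl)oxy]benzoate
Product: 15 (3R,3aS,4S,8aR)-4-[(tert-butyldimethylsilyl)oxy]-7-hydroxy-6,8a-dimethyl-3-(propan-2-yl)-1,2,3,3a,4,7,8,8a-octahydroazulen-3-yl 4-[(tert-butyldimethylsilyl)oxy]benzoate (C7 epimers)
Conditions: SeO2 (cat.), t-BuOOH, CH2Cl2, rt
Reagents that add atoms: tert-butyl hydroperoxide (terminal oxidant and net oxygen source), CC(C)(C)OO; selenium dioxide (oxygen-transfer catalyst), O=[Se]=O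
Why: Riley allylic oxidation (ene reaction then [2,3]-sigmatropic shift) should hydroxylate the ring CH2 next to the more substituted alkene carbon (C7) and leave the silyloxy-bearing C4–H on the less substituted side untouched; the configuration of the new carbinol is irrelevant because it is oxidised in the next step.

Step 8
Reactants: 15 (3R,3aS,4S,8aR)-4-[(tert-butyldimethylsilyl)oxy]-7-hydroxy-6,8a-dimethyl-3-(propan-2-yl)-1,2,3,3a,4,7,8,8a-octahydroazulen-3-yl 4-[(tert-butyldimethylsilyl)oxy]benzoate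
Product: 16 (3R,3aS,4S,8aR)-4-[(tert-butyldimethylsilyl)oxy]-6,8a-dimethyl-7-oxo-3-(propan-2-yl)-1,2,3,3a,4,7,8,8a-octahydroazulen-3-yl 4-[(tert-butyldimethylsilyl)oxy]benzoate
Conditions: Dess–Martin periodinane, CH2Cl2, rt
Reagents that add atoms: none
Why: Dess–Martin oxidation converts the secondary allylic alcohol into the conjugated enone under near-neutral conditions that should spare both silyl ethers and the tertiary ester.

Step 9
Reactants: 16 (3R,3aS,4S,8aR)-4-[(tert-butyldimethylsilyl)oxy]-6,8a-dimethyl-7-oxo-3-(propan-2-yl)-1,2,3,3a,4,7,8,8a-octahydroazulen-3-yl 4-[(tert-butyldimethylsilyl)oxy]benzoate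
Product: 17 (3R,3aS,4S,8aR)-4-hydroxy-6,8a-dimethyl-7-oxo-3-(propan-2-yl)-1,2,3,3a,4,7,8,8a-octahydroazulen-3-yl 4-hydroxybenzoate
Conditions: HF·pyridine, THF, 0 °C to rt
Reagents that add atoms: none
Why: Hydrogen fluoride–pyridine cleaves the aryl and the secondary alkyl silyl ether in one operation, and the acidic, non-basic medium should prevent 1,3-acyl migration from the tertiary O3 to the liberated 4-hydroxyl and elimination next to the enone.

Compound list
1 | 3-methylcyclopent-2-en-1-one | CC1=CC(=O)CC1 | starting material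
2 | 4-bromo-2-methylbut-1-ene | C=C(C)CCBr | starting material
3 | prop-2-enal (acrolein) | C=CC=O | starting material
4 | (3-methylbut-3-en-1-yl)magnesium bromide | C=C(C)CC[Mg]Br | intermediate
5 | bromomagnesium (3S)-3-methyl-3-(3-methylbut-3-en-1-yl)cyclopent-1-en-1-olate | Br[Mg]OC1=C[C@](C)(CC1)CCC(C)=C | intermediate
6 | (2S,3S)-2-[(1S)-1-hydroxyprop-2-en-1-yl]-3-methyl-3-(3-methylbut-3-en-1-yl)cyclopentan-1-one | C=C[C@H](O)[C@@H]1[C@](C)(CCC1=O)CCC(C)=C | intermediate
7 | (2S,3S)-2-[(1S)-1-[(tert-butyldimethylsilyl)oxy]prop-2-en-1-yl]-3-methyl-3-(3-methylbut-3-en-1-yl)cyclopentan-1-one | C=C[C@H](O[Si](C)(C)C(C)(C)C)[C@@H]1[C@](C)(CCC1=O)CCC(C)=C | intermediate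
8 | (1R,2S,3S)-2-[(1S)-1-[(tert-butyldimethylsilyl)oxy]prop-2-en-1-yl]-3-methyl-3-(3-methylbut-3-en-1-yl)-1-(propan-2-yl)cyclopentan-1-ol | C=C[C@H](O[Si](C)(C)C(C)(C)C)[C@@H]1[C@](C)(CC[C@@]1(O)C(C)C)CCC(C)=C | intermediate
9 | (3R,3aS,4S,8aS)-4-[(tert-butyldimethylsilyl)oxy]-6,8a-dimethyl-3-(propan-2-yl)-1,2,3,3a,4,7,8,8a-octahydroazulen-3-ol | CC1=C[C@H](O[Si](C)(C)C(C)(C)C)[C@@H]2[C@](C)(CC[C@@]2(O)C(C)C)CC1 | intermediate
10 | potassium (3R,3aS,4S,8aS)-4-[(tert-butyldimethylsilyl)oxy]-6,8a-dimethyl-3-(propan-2-yl)-1,2,3,3a,4,7,8,8a-octahydroazulen-3-olate | CC1=C[C@H](O[Si](C)(C)C(C)(C)C)[C@@H]2[C@](C)(CC[C@@]2([O-])C(C)C)CC1.[K+] | intermediate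
11 | (3R,3aS,4S,8aS)-4-[(tert-butyldimethylsilyl)oxy]-6,8a-dimethyl-3-(propan-2-yl)-1,2,3,3a,4,7,8,8a-octahydroazulen-3-yl 1H-imidazole-1-carboxylate | CC1=C[C@H](O[Si](C)(C)C(C)(C)C)[C@@H]2[C@](C)(CC[C@@]2(OC(=O)n2ccnc2)C(C)C)CC1 | intermediate
12 | (4-bromophenoxy)(tert-butyl)dimethylsilane | CC(C)(C)[Si](C)(C)Oc1ccc(Br)cc1 | starting material
13 | {4-[(tert-butyldimethylsilyl)oxy]phenyl}magnesium bromide | CC(C)(C)[Si](C)(C)Oc1ccc([Mg]Br)cc1 | intermediate
14 | (3R,3aS,4S,8aS)-4-[(tert-butyldimethylsilyl)oxy]-6,8a-dimethyl-3-(propan-2-yl)-1,2,3,3a,4,7,8,8a-octahydroazulen-3-yl 4-[(tert-butyldimethylsilyl)oxy]benzoate | CC1=C[C@H](O[Si](C)(C)C(C)(C)C)[C@@H]2[C@](C)(CC[C@@]2(OC(=O)c2ccc(O[Si](C)(C)C(C)(C)C)cc2)C(C)C)CC1 | intermediate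
15 | (3R,3aS,4S,8aR)-4-[(tert-butyldimethylsilyl)oxy]-7-hydroxy-6,8a-dimethyl-3-(propan-2-yl)-1,2,3,3a,4,7,8,8a-octahydroazulen-3-yl 4-[(tert-butyldimethylsilyl)oxy]benzoate (C7 epimers) | CC1=C[C@H](O[Si](C)(C)C(C)(C)C)[C@@H]2[C@](C)(CC[C@@]2(OC(=O)c2ccc(O[Si](C)(C)C(C)(C)C)cc2)C(C)C)CC1O | intermediate
16 | (3R,3aS,4S,8aR)-4-[(tert-butyldimethylsilyl)oxy]-6,8a-dimethyl-7-oxo-3-(propan-2-yl)-1,2,3,3a,4,7,8,8a-octahydroazulen-3-yl 4-[(tert-butyldimethylsilyl)oxy]benzoate | CC1=C[C@H](O[Si](C)(C)C(C)(C)C)[C@@H]2[C@](C)(CC[C@@]2(OC(=O)c2ccc(O[Si](C)(C)C(C)(C)C)cc2)C(C)C)CC1=O | intermediate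
17 | (3R,3aS,4S,8aR)-4-hydroxy-6,8a-dimethyl-7-oxo-3-(propan-2-yl)-1,2,3,3a,4,7,8,8a-octahydroazulen-3-yl 4-hydroxybenzoate | CC1=C[C@H](O)[C@@H]2[C@](C)(CC[C@@]2(OC(=O)c2ccc(O)cc2)C(C)C)CC1=O | target

Total step count: 9
Longest linear sequence: 9 steps (1 to 17; the aryl Grignard reagent is made in the flask in step 6)

Steps most likely to fail

Step 1. The catalyst may discriminate poorly between the enantiofaces of the five-membered enone, and the aldol may lose diastereocontrol, both in the choice of enolate face and in the syn/anti sense. The fallback sets out from Grignard reagent 4 and comes back at 6, and it reverses the roles of the two β-substituents. Reagent 4 is added to commercial 3-ethoxycyclopent-2-en-1-one and the adduct is hydrolysed with acid (Stork–Danheiser transposition) to 3-(3-methylbut-3-en-1-yl)cyclopent-2-en-1-one F1. Copper/chiral ligand-catalysed conjugate addition of trimethylaluminium, with methyl now the incoming group, should give the dimethylaluminium (3S)-enolate F2 in the flask. Its aldol addition to acrolein 3 at low temperature returns 6.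

Step 3. The congested carbonyl may be enolised or reduced instead of attacked, silanolate may be lost by β-elimination, and facial control on the flexible monocycle may be poor. The fallback sets out from 7 and comes back at 9. Ring-closing metathesis of 7 first should give the rigid bicyclic ketone (3aS,4S,8aS)-4-[(tert-butyldimethylsilyl)oxy]-6,8a-dimethyl-2,3a,4,7,8,8a-hexahydroazulen-3(1H)-one F3. The smaller sp2 nucleophile from isopropenylmagnesium bromide and CeCl3 should then add anti to the angular methyl to give the tertiary allylic alcohol (3S,3aS,4S,8aS)-4-[(tert-butyldimethylsilyl)oxy]-6,8a-dimethyl-3-(prop-1-en-2-yl)-1,2,3,3a,4,7,8,8a-octahydroazulen-3-ol F4. Hydrogenation of the 1,1-disubstituted alkene with Wilkinson's catalyst, which should leave the trisubstituted ring alkene alone, returns 9.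

Step 7. The ene reaction may be slow at an alkene shielded by the neighbouring silyloxy group, the vinylic methyl may be oxidised in competition, and over-oxidation may occur. The fallback sets out from 8 and comes back at 16; it oxidises the unhindered open-chain alkene before the ring is closed. Alcohol 8 is deprotonated with KH to the potassium alkoxide F5 and acylated with CDI to the imidazole-1-carboxylate F6. Aryl Grignard reagent 13 converts F6 into the monocyclic 4-[(tert-butyldimethylsilyl)oxy]benzoate F7 by the same key reaction. Riley oxidation of the 2-methylalk-1-ene in F7 at its allylic CH2 should give the allylic alcohol F8, and Dess–Martin oxidation then gives the isopropenyl ketone F9. Ring-closing metathesis of F9 with the enone as one partner closes the cycloheptenone and returns 16.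

Further compounds
F1 | step 1 | 3-(3-methylbut-3-en-1-yl)cyclopent-2-en-1-one | C=C(C)CCC1=CC(=O)CC1
F2 | step 1 | dimethylaluminium (3S)-3-methyl-3-(3-methylbut-3-en-1-yl)cyclopent-1-en-1-olate | C[Al](C)OC1=C[C@](C)(CC1)CCC(C)=C
F3 | step 3 | (3aS,4S,8aS)-4-[(tert-butyldimethylsilyl)oxy]-6,8a-dimethyl-2,3a,4,7,8,8a-hexahydroazulen-3(1H)-one | CC1=C[C@H](O[Si](C)(C)C(C)(C)C)[C@@H]2[C@](C)(CCC2=O)CC1
F4 | step 3 | (3S,3aS,4S,8aS)-4-[(tert-butyldimethylsilyl)oxy]-6,8a-dimethyl-3-(prop-1-en-2-yl)-1,2,3,3a,4,7,8,8a-octahydroazulen-3-ol | CC1=C[C@H](O[Si](C)(C)C(C)(C)C)[C@@H]2[C@](C)(CC[C@@]2(O)C(C)=C)CC1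
F5 | step 7 | potassium (1R,2S,3S)-2-[(1S)-1-[(tert-butyldimethylsilyl)oxy]prop-2-en-1-yl]-3-methyl-3-(3-methylbut-3-en-1-yl)-1-(propan-2-yl)cyclopentan-1-olate | C=C[C@H](O[Si](C)(C)C(C)(C)C)[C@@H]1[C@](C)(CC[C@@]1([O-])C(C)C)CCC(C)=C.[K+]
F6 | step 7 | (1R,2S,3S)-2-[(1S)-1-[(tert-butyldimethylsilyl)oxy]prop-2-en-1-yl]-3-methyl-3-(3-methylbut-3-en-1-yl)-1-(propan-2-yl)cyclopentyl 1H-imidazole-1-carboxylate | C=C[C@H](O[Si](C)(C)C(C)(C)C)[C@@H]1[C@](C)(CC[C@@]1(OC(=O)n1ccnc1)C(C)C)CCC(C)=C
F7 | step 7 | (1R,2S,3S)-2-[(1S)-1-[(tert-butyldimethylsilyl)oxy]prop-2-en-1-yl]-3-methyl-3-(3-methylbut-3-en-1-yl)-1-(propan-2-yl)cyclopentyl 4-[(tert-butyldimethylsilyl)oxy]benzoate | C=C[C@H](O[Si](C)(C)C(C)(C)C)[C@@H]1[C@](C)(CC[C@@]1(OC(=O)c1ccc(O[Si](C)(C)C(C)(C)C)cc1)C(C)C)CCC(C)=C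
F8 | step 7 | (1R,2S,3R)-2-[(1S)-1-[(tert-butyldimethylsilyl)oxy]prop-2-en-1-yl]-3-(2-hydroxy-3-methylbut-3-en-1-yl)-3-methyl-1-(propan-2-yl)cyclopentyl 4-[(tert-butyldimethylsilyl)oxy]benzoate (carbinol epimers) | C=C[C@H](O[Si](C)(C)C(C)(C)C)[C@@H]1[C@](C)(CC[C@@]1(OC(=O)c1ccc(O[Si](C)(C)C(C)(C)C)cc1)C(C)C)CC(O)C(C)=C
F9 | step 7 | (1R,2S,3R)-2-[(1S)-1-[(tert-butyldimethylsilyl)oxy]prop-2-en-1-yl]-3-methyl-3-(3-methyl-2-oxobut-3-en-1-yl)-1-(propan-2-yl)cyclopentyl 4-[(tert-butyldimethylsilyl)oxy]benzoate | C=C[C@H](O[Si](C)(C)C(C)(C)C)[C@@H]1[C@](C)(CC[C@@]1(OC(=O)c1ccc(O[Si](C)(C)C(C)(C)C)cc1)C(C)C)CC(=O)C(C)=C
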